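**Retrosynthetic overview**
- The target is opened back to a cis-fused bicyclic lactol: the hemiacetal carbon becomes the ring methyl group, and the lactol oxygen becomes the free benzylic OH.
- The lactol comes from the corresponding 4,8-diaryl-3,7-dioxabicyclo[3.3.0]octan-2-one by partial reduction.
- The lactone is assembled in one flask from an arylidene Meldrum's acid and an aryl glycidol. Ring A (the oxolane) closes first by C–C bond formation (enolate opens the epoxide); ring B (the γ-lactone) closes second by O-acylation, followed by loss of acetone and CO2.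
- The glycidol comes from Sharpless epoxidation of (E)-3,4-dimethoxycinnamyl alcohol; the arylidene Meldrum's acid comes from veratraldehyde.
- Stereochemistry: the epoxidation fixes the carbinol carbon and, after SN2 inversion, the neighbouring ring carbon; cis ring fusion fixes the methyl-bearing carbon; the reversible oxa-Michael step places the 2-aryl group trans.

Assumption: veratraldehyde, Meldrum's acid, (E)-3,4-dimethoxycinnamyl alcohol and p-toluenesulfonohydrazide are bought as catalogue chemicals; bicyclic locants follow 3,7-dioxabicyclo[3.3.0]octane numbering (C-1/C-5 ring fusion, C-2 carbonyl or hemiacetal carbon).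

**Step 1**
Reactants: 1 3,4-dimethoxybenzaldehyde (veratraldehyde); 2 2,2-dimethyl-1,3-dioxane-4,6-dione (Meldrum's acid)
Product: 3 5-[(3,4-dimethoxyphenyl)methylidene]-2,2-dimethyl-1,3-dioxane-4,6-dione
Conditions: H2O, 75 °C, 2 h; product filtered off and dried
Reagents that add atoms: none
Why: Knoevenagel condensation of the very acidic Meldrum's acid with an aromatic aldehyde runs without catalyst in hot water and the product precipitates; no stereocentre is formed.

**Step 2**
Reactants: 4 (E)-3-(3,4-dimethoxyphenyl)prop-2-en-1-ol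
Product: 5 [(2S,3S)-3-(3,4-dimethoxyphenyl)oxiran-2-yl]methanol
Conditions: Ti(OiPr)4 (10 mol%), L-(+)-diethyl tartrate (12 mol%), t-BuOOH (2 equiv, in isooctane), 4 Å MS, CH2Cl2, −25 °C; cold NaOH/NaCl work-up; Et3N-washed SiO2
Reagents that add atoms: tert-butyl hydroperoxide, CC(C)(C)OO
Why: Sharpless asymmetric epoxidation of an (E)-allylic alcohol, in which the L-(+)-tartrate catalyst gives the (2S,3S)-trans-epoxide (as for cinnamyl alcohol); this sets the later carbinol carbon directly and the later C-5 after inversion, and the electron-rich epoxide is kept away from acid throughout.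

**Step 3**
Reactants: 3 5-[(3,4-dimethoxyphenyl)methylidene]-2,2-dimethyl-1,3-dioxane-4,6-dione; 5 [(2S,3S)-3-(3,4-dimethoxyphenyl)oxiran-2-yl]methanol
Product: 9 (1S,4R,5R,8S)-4,8-bis(3,4-dimethoxyphenyl)-3,7-dioxabicyclo[3.3.0]octan-2-one, via oxa-Michael adduct 6 (not isolated), via spiro hydroxy dioxanedione 7 (not isolated), via lactone carboxylic acid 8 (not isolated)
Conditions: Cs2CO3 (1.1 equiv), 4 Å MS, DMF, 0 → 60 °C; then AcOH (4 equiv), 110 °C
Reagents that add atoms: none
Why: Proposed new method: the hydroxyl of 5 adds reversibly to the strongly electrophilic alkylidene Meldrum's acid 3 (oxa-Michael addition) to give the stabilised caesium enolate of 6, which opens the epoxide by irreversible 5-exo SN2 attack at the non-benzylic carbon (ring A; inversion gives C-5, the untouched benzylic C–O becomes C-4, and because the addition is reversible the C-8 aryl is expected to end up trans to the new side chain across the spiro centre), after which the freed benzylic alkoxide of 7 acylates the cis carbonyl of the dioxanedione with loss of acetone (ring B) and the malonic half-acid 8 loses CO2 on heating with protonation to the only possible cis-fused lactone (C-1); the closest known reactions are the malonate–epoxide γ-butyrolactone synthesis, Stork-type exo opening of epoxides by tethered carbanions and Michael-initiated ring closure.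

**Step 4**
Reactants: 9 (1S,4R,5R,8S)-4,8-bis(3,4-dimethoxyphenyl)-3,7-dioxabicyclo[3.3.0]octan-2-one
Product: 10 (1S,4R,5R,8S)-4,8-bis(3,4-dimethoxyphenyl)-3,7-dioxabicyclo[3.3.0]octan-2-ol (both C-2 epimers)
Conditions: i-Bu2AlH (1.2 equiv), CH2Cl2, −78 °C; aqueous KNaC4H4O6
Reagents that add atoms: none
Why: Partial reduction of a γ-lactone to the lactol with i-Bu2AlH at −78 °C, where the tetrahedral aluminium alkoxide survives until work-up; the existing stereocentres are untouched and the new hemiacetal carbon is an inconsequential mixture.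

**Step 5**
Reactants: 10 (1S,4R,5R,8S)-4,8-bis(3,4-dimethoxyphenyl)-3,7-dioxabicyclo[3.3.0]octan-2-ol; 11 4-methylbenzenesulfonohydrazide
Product: 13 (R)-(3,4-dimethoxyphenyl)[(3R,4S,5S)-5-(3,4-dimethoxyphenyl)-4-methyloxolan-3-yl]methanol, via open-chain tosylhydrazone 12 (not isolated)
Conditions: 11 (1.1 equiv), 4 Å MS, CHCl3, 40 °C; then catecholborane (3 equiv), 0 °C; then CH3CO2Na·3H2O (4 equiv), 60 °C
Reagents that add atoms: none
Why: The lactol equilibrates with the γ-hydroxy aldehyde, which condenses with 11 to give 12; catecholborane then adds hydride to C=N and acetate-induced loss of sulfinate gives a diazene that expels N2 with hydrogen transfer to carbon (Caglioti-type tosylhydrazone reduction, Kabalka variant), so the masked aldehyde carbon becomes the methyl group under near-neutral conditions and the adjacent stereocentre, the β-ether oxygen and the benzylic alcohol are left alone.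

**Compound list**
1 | 3,4-dimethoxybenzaldehyde | COc1ccc(C=O)cc1OC | starting material
2 | 2,2-dimethyl-1,3-dioxane-4,6-dione | CC1(C)OC(=O)CC(=O)O1 | starting material
3 | 5-[(3,4-dimethoxyphenyl)methylidene]-2,2-dimethyl-1,3-dioxane-4,6-dione | COc1ccc(C=C2C(=O)OC(C)(C)OC2=O)cc1OC | intermediate
4 | (E)-3-(3,4-dimethoxyphenyl)prop-2-en-1-ol | COc1ccc(/C=C/CO)cc1OC | starting material
5 | [(2S,3S)-3-(3,4-dimethoxyphenyl)oxiran-2-yl]methanol | OC[C@@H]1O[C@H]1c1ccc(OC)c(OC)c1 | intermediate
6 | 5-[(S)-(3,4-dimethoxyphenyl){[(2S,3S)-3-(3,4-dimethoxyphenyl)oxiran-2-yl]methoxy}methyl]-2,2-dimethyl-1,3-dioxane-4,6-dione (not isolated; present as caesium enolate) | COc1ccc([C@@H](OC[C@@H]2O[C@H]2c3ccc(OC)c(OC)c3)C4C(=O)OC(C)(C)OC4=O)cc1OC | intermediate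
7 | (2'R,4'R)-2'-(3,4-dimethoxyphenyl)-4'-[(R)-(3,4-dimethoxyphenyl)(hydroxy)methyl]-2,2-dimethylspiro[1,3-dioxane-5,3'-oxolane]-4,6-dione (not isolated; present as caesium alkoxide) | COc1ccc([C@H]2OC[C@H]([C@@H](O)c3ccc(OC)c(OC)c3)C24C(=O)OC(C)(C)OC4=O)cc1OC | intermediate
8 | (1S,4R,5R,8R)-4,8-bis(3,4-dimethoxyphenyl)-2-oxo-3,7-dioxabicyclo[3.3.0]octane-1-carboxylic acid (not isolated) | COc1ccc([C@H]2OC[C@@H]3[C@H](c4ccc(OC)c(OC)c4)OC(=O)[C@]23C(=O)O)cc1OC | intermediate
9 | (1S,4R,5R,8S)-4,8-bis(3,4-dimethoxyphenyl)-3,7-dioxabicyclo[3.3.0]octan-2-one | COc1ccc([C@H]2OC[C@@H]3[C@H](c4ccc(OC)c(OC)c4)OC(=O)[C@H]23)cc1OC | intermediate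
10 | (1S,4R,5R,8S)-4,8-bis(3,4-dimethoxyphenyl)-3,7-dioxabicyclo[3.3.0]octan-2-ol (C-2 epimers) | COc1ccc([C@H]2OC[C@@H]3[C@H](c4ccc(OC)c(OC)c4)OC(O)[C@H]23)cc1OC | intermediate
11 | 4-methylbenzenesulfonohydrazide | Cc1ccc(S(=O)(=O)NN)cc1 | starting material
12 | N'-({(2S,3R,4R)-2-(3,4-dimethoxyphenyl)-4-[(R)-(3,4-dimethoxyphenyl)(hydroxy)methyl]oxolan-3-yl}methylidene)-4-methylbenzenesulfonohydrazide (not isolated) | COc1ccc([C@H]2OC[C@H]([C@@H](O)c3ccc(OC)c(OC)c3)[C@@H]2C=NNS(=O)(=O)c4ccc(C)cc4)cc1OC | intermediate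
13 | (R)-(3,4-dimethoxyphenyl)[(3R,4S,5S)-5-(3,4-dimethoxyphenyl)-4-methyloxolan-3-yl]methanol | COc1ccc([C@H]2OC[C@H]([C@@H](O)c3ccc(OC)c(OC)c3)[C@@H]2C)cc1OC | target

**Totals**
Total step count: 5. Longest linear sequence: 4 steps (steps 2, 3, 4 and 5 from compound 4).

**Steps most likely to fail, with fallbacks**

Step 3 is the riskiest. The Meldrum's enolate may be too weak a nucleophile for the epoxide, attack at the benzylic epoxide carbon (6-endo) may compete, and the C-8 aryl epimer may form. The fallback sets out from 1 and uses 5. Condensation of 1 with dimethyl malonate (piperidine, AcOH, toluene, reflux with water removal) gives dimethyl 2-[(3,4-dimethoxyphenyl)methylidene]propanedioate F1. Treating F1 and 5 with NaH in THF (0 → 50 °C) runs the same relay through the much more nucleophilic malonate carbanion: oxa-Michael addition, epoxide opening and lactonisation with loss of methoxide give methyl (1S,4R,5R,8R)-4,8-bis(3,4-dimethoxyphenyl)-2-oxo-3,7-dioxabicyclo[3.3.0]octane-1-carboxylate F2, which can be isolated and purified. Krapcho dealkoxycarbonylation of F2 (LiCl, wet DMSO, 130 °C) then returns to the route at 9, the enolate being protonated to the cis-fused lactone.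

Step 2 is second. The 3,4-dimethoxyphenyl epoxide is easily opened by the Lewis-acidic titanium tartrate or on silica, which would cost yield and enantiopurity. The fallback sets out from 4. Silylation (t-BuMe2SiCl, imidazole, DMF) gives tert-butyl{[(2E)-3-(3,4-dimethoxyphenyl)prop-2-en-1-yl]oxy}dimethylsilane F3. Dioxirane epoxidation with the L-fructose-derived enantiomer of the Shi ketone (30 mol%, KHSO5, K2CO3, buffer pH 10.5, MeCN/dimethoxymethane, 0 °C) avoids any Lewis acid and gives tert-butyl{[(2S,3S)-3-(3,4-dimethoxyphenyl)oxiran-2-yl]methoxy}dimethylsilane F4. Desilylation with Bu4NF in THF at 0 °C returns to the route at 5.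

Step 5 is third. The lactol may be reluctant to open to the tosylhydrazone, or may sit as a cyclic N-sulfonyl hydrazino acetal that is reduced only slowly. The fallback sets out from 10. Reaction with 1,2-bis(tert-butyldimethylsilyl)hydrazine and catalytic Sc(OSO2CF3)3 in CH2Cl2 gives the N-silyl hydrazone tert-butyl(dimethyl)silyl hydrazone of (2S,3R,4R)-2-(3,4-dimethoxyphenyl)-4-[(R)-(3,4-dimethoxyphenyl)(hydroxy)methyl]oxolane-3-carbaldehyde F5. Exposure of F5 to KOC(CH3)3 in t-BuOH/DMSO at room temperature effects a low-temperature Wolff–Kishner reduction (base-induced diimide-anion pathway instead of hydride reduction) and returns to the route at 13.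

**Further compounds**
F1 | step 3 | dimethyl 2-[(3,4-dimethoxyphenyl)methylidene]propanedioate | COC(=O)C(=Cc1ccc(OC)c(OC)c1)C(=O)OC
F2 | step 3 | methyl (1S,4R,5R,8R)-4,8-bis(3,4-dimethoxyphenyl)-2-oxo-3,7-dioxabicyclo[3.3.0]octane-1-carboxylate | COc1ccc([C@H]2OC[C@@H]3[C@H](c4ccc(OC)c(OC)c4)OC(=O)[C@]23C(=O)OC)cc1OC
F3 | step 2 | tert-butyl{[(2E)-3-(3,4-dimethoxyphenyl)prop-2-en-1-yl]oxy}dimethylsilane | COc1ccc(/C=C/CO[Si](C)(C)C(C)(C)C)cc1OC
F4 | step 2 | tert-butyl{[(2S,3S)-3-(3,4-dimethoxyphenyl)oxiran-2-yl]methoxy}dimethylsilane | CC(C)(C)[Si](C)(C)OC[C@@H]1O[C@H]1c1ccc(OC)c(OC)c1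
F5 | step 5 | (2S,3R,4R)-2-(3,4-dimethoxyphenyl)-4-[(R)-(3,4-dimethoxyphenyl)(hydroxy)methyl]oxolane-3-carbaldehyde N-[tert-butyl(dimethyl)silyl]hydrazone | COc1ccc([C@H]2OC[C@H]([C@@H](O)c3ccc(OC)c(OC)c3)[C@@H]2C=NN[Si](C)(C)C(C)(C)C)cc1OC
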